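Remark on numbering: locants follow cyathane numbering (ring A = C1–C4, C9; ring B = C4–C9; ring C = C5, C6, C10–C14; C15 = methyl on C12; C16 = methyl on C6; C17 = oxygenated carbon on C9; C18–C20 = lactone carbons on C3). β is the face of the tricycle that carries C17.

## Structural features

- The target is a cyathane-type diterpenoid: five-membered ring A is trans-fused to six-membered ring B, which is trans-fused to seven-membered ring C. An α-methylene-γ-butyrolactone (C18=C19, C20, O) is cis-fused to ring A across C2–C3.
- Six contiguous stereocenters lie on rings A and B: C2 (O β), C3 (OH α, C18 β), C4 (H α), C5 (H β), C6 (CH3 α) and C9 (CH2OAc β). C12 and C13 carry a β-epoxide.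
- The quaternary carbons C6 and C9 are para on ring B and anti, with the anti pair C4–H/C5–H between them. This is an all-axial trans-anti-trans array.
- Fragile groups are the α-methylene lactone (Michael acceptor), the tertiary β-hydroxy lactone (retro-aldol), the trisubstituted epoxide (acid) and the primary acetate (base). Any C3 ketone intermediate can epimerize C4 towards the cis-hydrindanone.
- Rings B and C carry no oxygen except the epoxide. C7, C8, C10, C11 and C14 are bare methylenes, so carbonyl-based annulations would leave oxygen to excise.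
- The real difficulty is the C5–C6 bond (tertiary to quaternary) at the B/C junction, the four contiguous ring B stereocenters, and a trisubstituted alkene placed exactly at C12=C13 of the seven-membered ring.
- The key step exploits this feature: C11, C12(CH3), C13, C14 and C6 are, atom for atom, a ring-opened 1-methyl-2-isopropenylcyclopropane (ring carbons C13, C14, C6), and C5–C10 is a vinyl group on C4. The two units can be joined across C5–C6 and C10–C11 in one operation.

## Logic of the disconnections

**23 to 22.** The C12–O and C13–O bonds are cut. The acid-labile epoxide is best made last, and the precursor has one stereocenter pair fewer. The forward step needs β-face epoxidation of C12=C13 while the electron-poor C18=C19 is left alone.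

**22 to 21.** The C3–C18 bond is cut, which opens the lactone ring. The acrylate hangs from O-2β, so the tether can deliver C18 only to the β face of a C3 ketone. This settles C3 without relying on the intrinsic facial bias of the ketone. The forward step needs an intramolecular Morita–Baylis–Hillman closure onto a ketone without epimerization at C2 or C4.

**21 to 20 to 18.** The C2–O bond and then the C2–Br bond are cut. Oxygen is placed on the hindered β face by SN2 inversion of a bromide that enters from the open α face. The forward steps need kinetic enolization of 18 towards C2 (through 19) and a clean displacement.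

**18 to 17 to 16.** Only the oxidation level and protection at C3 change. The C3 ketone is unveiled late and under neutral conditions, because C4 is epimerizable once it is there.

**16 to 15 (key).** The C5–C6 and C10–C11 bonds are cut. Rings B and C, the C5 stereocenter and the C12=C13 alkene all go back to a monocyclic ring A carrying a vinyl group and a tethered cis-vinylcyclopropane. In one sentence: a [Rh(CO)2Cl]2-catalysed intramolecular (5+2) cycloaddition of 15 closes rings B and C at once. The gain is two rings, two C–C bonds and no oxygen to remove. The demand is opening of the more substituted cyclopropane bond and trans-selective insertion.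

**15 to 14 to 13.** The C17 oxidation level is adjusted (ester to acetoxymethyl). The ester that activated ring A for C–C bond formation becomes the acetate of the target.

**13 to 12 + 8.** The C8–C9 bond at the quaternary carbon is cut. This is a convergent union of two fragments of similar size (eight and nine skeletal carbons). The forward alkylation must occur anti to the vinyl group on C4.

**12 to 11 to 10 to 9.** The C4–C5 bond is cut (conjugate addition of vinyl anti to the C3 silyloxy group), then the C3–H bond (enantioselective ketone reduction). One catalyst-set stereocenter is relayed to C4 and then C9.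

**8 to 7 to 6 to 5.** The iodide goes back to the alcohol, and the isopropenyl group to the lactone carbonyl (C12–CH3 and C12=CH2 bonds cut).

**5 to 4 to 2 to 1.** The C13–C6 and C13–C14 bonds of the cyclopropane are cut (intramolecular cyclopropanation). The six-membered lactone in 5 is a ring that is not in the target. It is made on purpose to force C12 cis to C7 on the cyclopropane and to carry the absolute configuration, and it is cleaved in step 4.

## Other disconnections considered

**Alternative 1:** Cut C12=C13 (ring C by ring-closing metathesis) after stepwise annulation onto a Hajos–Parrish-type hydrindane. The forward key step would be metathesis of diene A1 with second-generation Grubbs catalyst to give 16. The C5/C6 pair of A1 would have to be built one bond at a time by enolate chemistry on a ring B ketone (C7) that the target lacks and that must later be excised beside a quaternary carbon. A hydrindenone precursor also favours the cis A/B junction on reduction. The chosen step forms both bonds and both rings from an oxygen-free precursor and should be several steps shorter.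

**Alternative 2:** Cut C1–C2, C2–C3 and C4–C9 by an intramolecular Pauson–Khand reaction (Co2(CO)8) of 1,7-enyne A2, closing rings A and B to cyclopentenone A3. C4 becomes sp2 in A3, so the trans A/B junction would depend on reducing a tetrasubstituted enone in a system that prefers cis. C9 would arise from a 1,1-disubstituted alkene in a 1,7-enyne, the least reactive substrate class. A2 still needs the C5/C6 pair on a preformed cycloheptene, so the main difficulty is only moved.

**Alternative 3:** Skeleton first, with the C17–O bond cut. The 2β-alcohol A4 (C17 as CH3) would be converted to its hydridosilyl ether, silylated at the δ-C–H bond of C17 ([Rh(cod)Cl]2/Xantphos, norbornene) and oxidized (Tamao–Fleming) to 1,4-diol A5. The geometry is favourable (O-2β and C17 are 1,3-cis on ring A). In the chosen plan, however, the C17 oxygen costs nothing, because it is the ester that activates 11 and 12. The C–H route adds three steps, needs a free 2β-hydroxyl before the lactone exists, competes with allylic C–H bonds, and does not address C5–C6.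

Key step: step 13

Assumption on the sense of induction: Rh2(5S-MEPY)4 is taken to give (1R,6R)-5; if the induction is the opposite, the 5R catalyst is used.

## Steps

Step 1
Reactants: 1 3-methylbut-3-en-1-ol
Product: 2 3-methylbut-3-en-1-yl 2-bromoacetate
Conditions: BrCH2COBr, NaHCO3, MeCN, 0 °C
Reagents that add atoms: bromoacetyl bromide, O=C(CBr)Br
Why: O-acylation of a primary alcohol by an acid bromide; the hydrogencarbonate buffer protects the acid-sensitive 1,1-disubstituted alkene.

Step 2
Reactants: 2 3-methylbut-3-en-1-yl 2-bromoacetate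
Product: 4 3-methylbut-3-en-1-yl 2-diazoacetate, via N-alkyl ditosylhydrazide 3 (not isolated)
Conditions: TsNHNHTs, DBU, THF, 0 °C
Reagents that add atoms: N,N'-bis(4-methylbenzenesulfonyl)hydrazine, Cc1ccc(cc1)S(=O)(=O)NNS(=O)(=O)c1ccc(C)cc1
Why: Diazoacetate synthesis by N-alkylation of the bis-sulfonylhydrazine with the bromoacetate, followed by base-induced loss of two sulfinate ions.

Step 3
Reactants: 4 3-methylbut-3-en-1-yl 2-diazoacetate
Product: 5 (1R,6R)-6-methyl-3-oxabicyclo[4.1.0]heptan-2-one
Conditions: Rh2(5S-MEPY)4 (1 mol %), CH2Cl2, reflux, slow addition of 4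
Reagents that add atoms: none
Why: Intramolecular cyclopropanation of a homoallylic diazoacetate by a chiral dirhodium carboxamidate carbenoid; the catalyst selects the alkene face (C6 and C13), and the six-membered lactone can only be cis-fused, which fixes C12 cis to C7.

Step 4
Reactants: 5 (1R,6R)-6-methyl-3-oxabicyclo[4.1.0]heptan-2-one
Product: 6 1-[(1R,2R)-2-(2-hydroxyethyl)-2-methylcyclopropyl]ethan-1-one
Conditions: MeLi (1.05 equiv), THF, −78 °C; sat. aq NH4Cl
Reagents that add atoms: methyllithium, [Li]C
Why: Mono-addition of an organolithium to a lactone: the lithium hemiketal alkoxide persists at −78 °C and gives the methyl ketone only on work-up; the ester tether is cleaved and neither stereocenter is touched.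

Step 5
Reactants: 6 1-[(1R,2R)-2-(2-hydroxyethyl)-2-methylcyclopropyl]ethan-1-one
Product: 7 2-[(1R,2S)-1-methyl-2-(prop-1-en-2-yl)cyclopropyl]ethan-1-ol
Conditions: Ph3PCH3Br, KHMDS (3 equiv each), THF, 0 °C to rt
Reagents that add atoms: methyltriphenylphosphonium bromide, C[P+](c1ccccc1)(c1ccccc1)c1ccccc1.[Br-]
Why: Wittig methylenation of the ketone with excess salt-free ylide (the first equivalent is spent on the hydroxyl); low temperature should avoid epimerization α to the cyclopropyl ketone, so the cis relation is kept.

Step 6
Reactants: 7 2-[(1R,2S)-1-methyl-2-(prop-1-en-2-yl)cyclopropyl]ethan-1-ol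
Product: 8 (1R,2S)-1-(2-iodoethyl)-1-methyl-2-(prop-1-en-2-yl)cyclopropane
Conditions: I2, PPh3, imidazole, CH2Cl2, 0 °C
Reagents that add atoms: iodine, II
Why: Appel-type iodination of a primary alcohol under neutral conditions that the vinylcyclopropane tolerates.

Step 7
Reactants: 9 methyl 3-oxocyclopent-1-ene-1-carboxylate
Product: 10 methyl (R)-3-hydroxycyclopent-1-ene-1-carboxylate
Conditions: (S)-Me-CBS oxazaborolidine (10 mol %), catecholborane, toluene, −78 °C
Reagents that add atoms: none
Why: Corey–Bakshi–Shibata 1,2-reduction; the ketone binds with its alkenyl (large) arm away from the catalyst, so hydride should add to the face that gives the R alcohol, the stereocenter from which C4 and C9 are relayed.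

Step 8
Reactants: 10 methyl (R)-3-hydroxycyclopent-1-ene-1-carboxylate
Product: 11 methyl (R)-3-[(tert-butyldimethylsilyl)oxy]cyclopent-1-ene-1-carboxylate
Conditions: TBSCl, imidazole, DMF, rt
Reagents that add atoms: tert-butyldimethylsilyl chloride, CC(C)(C)[Si](C)(C)Cl
Why: Standard silylation; the bulky ether is the control element for the next step and survives steps 9–13.

Step 9
Reactants: 11 methyl (R)-3-[(tert-butyldimethylsilyl)oxy]cyclopent-1-ene-1-carboxylate
Product: 12 methyl (2R,3R)-3-[(tert-butyldimethylsilyl)oxy]-2-vinylcyclopentane-1-carboxylate (C1 epimers)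
Conditions: CH2=CHMgBr (2.5 equiv), CuI (20 mol %), THF, −40 to −20 °C; aq NH4Cl
Reagents that add atoms: vinylmagnesium bromide, C=C[Mg]Br
Why: CuI-catalysed conjugate addition to the enoate; the vinyl group should enter C4 anti to the adjacent silyloxy group, as in additions to 4-silyloxycyclopentenones, and C9 need not be controlled because it is enolized next.

Step 10
Reactants: 12 methyl (2R,3R)-3-[(tert-butyldimethylsilyl)oxy]-2-vinylcyclopentane-1-carboxylate; 8 (1R,2S)-1-(2-iodoethyl)-1-methyl-2-(prop-1-en-2-yl)cyclopropane
Product: 13 methyl (1R,2R,3R)-3-[(tert-butyldimethylsilyl)oxy]-1-{2-[(1S,2S)-1-methyl-2-(prop-1-en-2-yl)cyclopropyl]ethyl}-2-vinylcyclopentane-1-carboxylate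
Conditions: LDA, THF, −78 °C; then 8, DMPU, −78 to −20 °C
Reagents that add atoms: none
Why: Ester enolate alkylation by a primary iodide creates the quaternary C9; the electrophile should enter anti to the adjacent vinyl group (the 1,2-anti relay of three-component prostaglandin couplings), placing C8 α and C17 β.

Step 11
Reactants: 13 the alkylated methyl ester
Product: 14 [(1R,2R,3R)-3-[(tert-butyldimethylsilyl)oxy]-1-{2-[(1S,2S)-1-methyl-2-(prop-1-en-2-yl)cyclopropyl]ethyl}-2-vinylcyclopentyl]methanol
Conditions: LiAlH4, Et2O, 0 °C
Reagents that add atoms: none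
Why: Hydride reduction of the neopentyl ester to the C17 alcohol; silyl ether, alkenes and cyclopropane are inert.

Step 12
Reactants: 14 the C17 alcohol
Product: 15 [(1R,2R,3R)-3-[(tert-butyldimethylsilyl)oxy]-1-{2-[(1S,2S)-1-methyl-2-(prop-1-en-2-yl)cyclopropyl]ethyl}-2-vinylcyclopentyl]methyl acetate
Conditions: Ac2O, pyridine, DMAP (cat.), CH2Cl2, rt
Reagents that add atoms: acetic anhydride, CC(=O)OC(C)=O
Why: Acetylation of the primary alcohol installs the acetate of the target early; it should survive every later step (no strong nucleophile or aqueous base is used after this point).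

Step 13
Reactants: 15 the vinyl/vinylcyclopropane acetate
Product: 16 17-acetoxy-3α-[(tert-butyldimethylsilyl)oxy]-18,19,20-trinorcyath-12-ene
Conditions: [Rh(CO)2Cl]2 (5 mol %), toluene (0.01 M), 100 °C
Reagents that add atoms: none
Why: Proposed new method: monovalent rhodium coordinates the isopropenyl group and inserts into the adjacent cyclopropane bond C13–C6 with retention at C6 (strain release) to give a σ-alkyl/π-allyl rhodacycle; the tethered vinyl group then inserts into the Rh–C6 bond (6-exo, closing ring B through the new C5–C6 bond) and C(sp3)–C(sp3) reductive elimination between C10 and the allyl terminus C11 closes ring C from an eight-membered rhodacycle, leaving the alkene exactly at C12=C13. The closest known reaction type is the rhodium-catalysed intramolecular (5+2) cycloaddition of ene-vinylcyclopropanes, including substrates whose alkene is tethered to the cyclopropane carbon cis to the vinyl group (five/seven-fused products); the proposal extends it to a four-atom tether (six-membered ring) and a fully substituted cyclopropane carbon. C6 keeps the configuration set in step 3, because C5 takes the place of C13. C5 is set in the insertion: ring A is trans-diequatorial on the forming chair of ring B, which makes C17 axial on the β face, so C10 must be equatorial to avoid a 1,3-diaxial clash and H-5 should end up β (trans-anti-trans). The step needs cleavage of the more substituted C13–C6 bond and not of C13–C14: only rhodium bound at C6 can reach the tethered alkene, and the cis geometry from step 3 lets the rhodacycle form. It also needs (5+2) and not (3+2) closure, which is the mode that cis-disposed tethers favour.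

Step 14
Reactants: 16 17-acetoxy-3α-[(tert-butyldimethylsilyl)oxy]-18,19,20-trinorcyath-12-ene
Product: 17 17-acetoxy-18,19,20-trinorcyath-12-en-3α-ol
Conditions: HF·pyridine, pyridine, THF, 0 °C to rt
Reagents that add atoms: none
Why: Buffered fluoride desilylation; the acetate and the trisubstituted alkene should be untouched.

Step 15
Reactants: 17 17-acetoxy-18,19,20-trinorcyath-12-en-3α-ol
Product: 18 17-acetoxy-18,19,20-trinorcyath-12-en-3-one
Conditions: Dess–Martin periodinane, NaHCO3, CH2Cl2, rt
Reagents that add atoms: none
Why: Dess–Martin oxidation under buffered, non-enolizing conditions, so that the 4α-H (trans ring fusion) next to the new ketone is not equilibrated.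

Step 16
Reactants: 18 17-acetoxy-18,19,20-trinorcyath-12-en-3-one
Product: 20 17-acetoxy-2α-bromo-18,19,20-trinorcyath-12-en-3-one, via trimethylsilyl enol ether 19 (not isolated)
Conditions: LiHMDS, TMSCl, THF, −78 °C; then NBS, THF, −78 to 0 °C
Reagents that add atoms: N-bromosuccinimide, O=C1CCC(=O)N1Br; chlorotrimethylsilane, C[Si](C)(C)Cl (its atoms stay in 19 only)
Why: Kinetic deprotonation at the C2 methylene (not at the hindered tertiary C4–H) with in situ silylation prevents enolate equilibration and C4 epimerization; NBS should attack the enol ether from the α face, anti to the β-axial C17 group that is 1,3 to C2.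

Step 17
Reactants: 20 17-acetoxy-2α-bromo-18,19,20-trinorcyath-12-en-3-one
Product: 21 17-acetoxy-2β-(acryloyloxy)-18,19,20-trinorcyath-12-en-3-one
Conditions: acrylic acid, Cs2CO3, DMF, 0 °C to rt
Reagents that add atoms: acrylic acid, C=CC(=O)O
Why: SN2 displacement of an α-bromo ketone by a carboxylate, accelerated by overlap with the carbonyl π*; inversion places the oxygen on the β face of C2.

Step 18
Reactants: 21 17-acetoxy-2β-(acryloyloxy)-18,19,20-trinorcyath-12-en-3-one
Product: 22 17-acetoxy-3α-hydroxycyatha-12,18(19)-dien-20,2β-olide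
Conditions: PMe3 (0.5 equiv), PhOH (0.5 equiv), THF, 0 °C to rt
Reagents that add atoms: none
Why: Intramolecular Morita–Baylis–Hillman reaction: the phosphine adds to the acrylate, the resulting enolate adds 5-exo-trig to the C3 ketone, and the phosphine is eliminated; because the ester hangs from O-2β the enolate can reach only the β face of C3, which makes the lactone cis-fused and the hydroxyl 3α.

Step 19
Reactants: 22 17-acetoxy-3α-hydroxycyatha-12,18(19)-dien-20,2β-olide
Product: 23 CNP0404717.1 (17-acetoxy-12β,13β-epoxy-3α-hydroxycyath-18(19)-en-20,2β-olide)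
Conditions: mCPBA (1.2 equiv), NaHCO3, CH2Cl2, 0 °C
Reagents that add atoms: 3-chloroperoxybenzoic acid, OOC(=O)c1cccc(Cl)c1
Why: Prilezhaev epoxidation; the electron-rich trisubstituted C12=C13 should react far faster than the acrylate-type C18=C19, and the peracid should approach anti to the α-axial C16 methyl on the neighbouring C6, giving the β-epoxide.

## Compound list

1 | 3-methylbut-3-en-1-ol | C=C(C)CCO | starting material
2 | 3-methylbut-3-en-1-yl 2-bromoacetate | C=C(C)CCOC(=O)CBr | intermediate
3 | 3-methylbut-3-en-1-yl 2-[1,2-bis(4-methylbenzenesulfonyl)hydrazin-1-yl]acetate | C=C(C)CCOC(=O)CN(NS(=O)(=O)c1ccc(C)cc1)S(=O)(=O)c1ccc(C)cc1 | intermediate (not isolated)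
4 | 3-methylbut-3-en-1-yl 2-diazoacetate | C=C(C)CCOC(=O)C=[N+]=[N-] | intermediate
5 | (1R,6R)-6-methyl-3-oxabicyclo[4.1.0]heptan-2-one | O=C1OCC[C@@]2(C)C[C@@H]12 | intermediate
6 | 1-[(1R,2R)-2-(2-hydroxyethyl)-2-methylcyclopropyl]ethan-1-one | CC(=O)[C@@H]1C[C@]1(C)CCO | intermediate
7 | 2-[(1R,2S)-1-methyl-2-(prop-1-en-2-yl)cyclopropyl]ethan-1-ol | OCC[C@@]1(C)C[C@H]1C(C)=C | intermediate
8 | (1R,2S)-1-(2-iodoethyl)-1-methyl-2-(prop-1-en-2-yl)cyclopropane (chain cis to isopropenyl) | ICC[C@@]1(C)C[C@H]1C(C)=C | intermediate
9 | methyl 3-oxocyclopent-1-ene-1-carboxylate | COC(=O)C1=CC(=O)CC1 | starting material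
10 | methyl (R)-3-hydroxycyclopent-1-ene-1-carboxylate | COC(=O)C1=C[C@H](O)CC1 | intermediate
11 | methyl (R)-3-[(tert-butyldimethylsilyl)oxy]cyclopent-1-ene-1-carboxylate | COC(=O)C1=C[C@H](O[Si](C)(C)C(C)(C)C)CC1 | intermediate
12 | methyl (2R,3R)-3-[(tert-butyldimethylsilyl)oxy]-2-vinylcyclopentane-1-carboxylate (vinyl trans to silyloxy; C1 epimers) | COC(=O)C1CC[C@@H](O[Si](C)(C)C(C)(C)C)[C@@H]1C=C | intermediate
13 | methyl (1R,2R,3R)-3-[(tert-butyldimethylsilyl)oxy]-1-{2-[(1S,2S)-1-methyl-2-(prop-1-en-2-yl)cyclopropyl]ethyl}-2-vinylcyclopentane-1-carboxylate (cyclopropane as in 8; ester cis to vinyl) | CC(C)(C)[Si](C)(C)O[C@@H]1CC[C@](C(=O)OC)(CC[C@@]2(C)C[C@H]2C(C)=C)[C@H]1C=C | intermediate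
14 | [(1R,2R,3R)-3-[(tert-butyldimethylsilyl)oxy]-1-{2-[(1S,2S)-1-methyl-2-(prop-1-en-2-yl)cyclopropyl]ethyl}-2-vinylcyclopentyl]methanol | CC(C)(C)[Si](C)(C)O[C@@H]1CC[C@](CO)(CC[C@@]2(C)C[C@H]2C(C)=C)[C@H]1C=C | intermediate
15 | [(1R,2R,3R)-3-[(tert-butyldimethylsilyl)oxy]-1-{2-[(1S,2S)-1-methyl-2-(prop-1-en-2-yl)cyclopropyl]ethyl}-2-vinylcyclopentyl]methyl acetate | CC(C)(C)[Si](C)(C)O[C@@H]1CC[C@](COC(C)=O)(CC[C@@]2(C)C[C@H]2C(C)=C)[C@H]1C=C | intermediate
16 | 17-acetoxy-3α-[(tert-butyldimethylsilyl)oxy]-18,19,20-trinorcyath-12-ene (4α-H, 5β-H, 6α-CH3, 9β-CH2OAc) | CC(C)(C)[Si](C)(C)O[C@@H]1CC[C@]2(COC(C)=O)CC[C@@]3(C)CC=C(C)CC[C@@H]3[C@H]21 | intermediate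
17 | 17-acetoxy-18,19,20-trinorcyath-12-en-3α-ol (ring fusions as in 16) | O[C@@H]1CC[C@]2(COC(C)=O)CC[C@@]3(C)CC=C(C)CC[C@@H]3[C@H]21 | intermediate
18 | 17-acetoxy-18,19,20-trinorcyath-12-en-3-one (4α-H, 5β-H) | O=C1CC[C@]2(COC(C)=O)CC[C@@]3(C)CC=C(C)CC[C@@H]3[C@H]21 | intermediate
19 | 17-acetoxy-3-(trimethylsilyloxy)-18,19,20-trinorcyatha-2,12-diene | C[Si](C)(C)OC1=CC[C@]2(COC(C)=O)CC[C@@]3(C)CC=C(C)CC[C@@H]3[C@H]21 | intermediate (not isolated)
20 | 17-acetoxy-2α-bromo-18,19,20-trinorcyath-12-en-3-one | O=C1[C@H](Br)C[C@]2(COC(C)=O)CC[C@@]3(C)CC=C(C)CC[C@@H]3[C@H]21 | intermediate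
21 | 17-acetoxy-2β-(acryloyloxy)-18,19,20-trinorcyath-12-en-3-one | O=C1[C@@H](OC(=O)C=C)C[C@]2(COC(C)=O)CC[C@@]3(C)CC=C(C)CC[C@@H]3[C@H]21 | intermediate
22 | 17-acetoxy-3α-hydroxycyatha-12,18(19)-dien-20,2β-olide | C=C1C(=O)O[C@H]2C[C@]3(COC(C)=O)CC[C@@]4(C)CC=C(C)CC[C@@H]4[C@H]3[C@@]12O | intermediate
23 | CNP0404717.1, 17-acetoxy-12β,13β-epoxy-3α-hydroxycyath-18(19)-en-20,2β-olide | C=C1C(=O)O[C@H]2C[C@]3(COC(C)=O)CC[C@@]4(C)C[C@H]5O[C@@]5(C)CC[C@@H]4[C@H]3[C@@]12O | target

## Step count and least certain steps

Total: 19 steps. Longest linear sequence: 16 steps (steps 1–6 and 10–19).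

**Step 13 (key step).** The most likely failures are:
- slow insertion into the hindered C13–C6 bond, so that alkene isomerization overtakes it;
- β-hydride elimination from the Rh–C10 alkyl after insertion, instead of reductive elimination;
- (3+2) closure in competition with (5+2).

Fallback with known reaction types only, from 14 back to 16. Cross-metathesis of 14 with phenyl vinyl sulfone (second-generation Hoveyda–Grubbs catalyst) would give the (E)-vinyl sulfone F1. Fe(acac)3/PhSiH3 in EtOH would transfer a hydrogen atom to the isopropenyl group; the cyclopropylcarbinyl radical opens to the tertiary C6 radical, which closes 6-exo (Giese) onto the vinyl sulfone to give the ring B sulfone F2. Here C6 is set anew in the chair transition state, a weaker control element than in step 13. Dianion formation (n-BuLi) and alkylation with 3-bromo-2-methylpropene would give F3. Na/Hg with Na2HPO4 in MeOH would remove the sulfonyl group to give diene F4. Ring-closing metathesis (second-generation Grubbs catalyst, toluene, 80 °C, loss of 2-methylpropene) would give the tricyclic alcohol F5, and acetylation (Ac2O, pyridine) would give 16.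

**Step 10.** The most likely failure is sluggish C-alkylation of the hindered, fully substituted ester enolate, with E2 elimination of the iodide taking over.

Fallback from 7 and 12 back to 13. Dess–Martin oxidation of 7 would give the aldehyde F6. Aldol addition of the lithium enolate of 12 to F6 (faster than alkylation, same facial preference at C9) would give the β-hydroxy ester F7 as C8 epimers. 1,1'-Thiocarbonyldiimidazole would give the thiocarbamate F8, and Barton–McCombie deoxygenation (Bu3SnH, AIBN) would give 13.

**Step 17.** The most likely failure is slow backside attack on the β face of C2 (syn to C17), which would allow bromide exchange, enolization with loss of configuration at C2, or elimination to the enone.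

Fallback from 18 back to 23, forming the C2–O bond intramolecularly. KHMDS/PhNTf2 would give the kinetic enol triflate F9. Stille coupling with allyl 2-(tributylstannyl)acrylate (Pd(PPh3)4, CuI, LiCl) would give the dienoate F10, and Pd(PPh3)4/morpholine would give the acid F11. mCPBA (2.2 equiv) would then epoxidize C12=C13 from the β face and C2=C3 from the α face to give F12 (not isolated). Its carboxyl group, held on the β face of C3, opens the 2α,3α-epoxide at C2 with inversion and gives 23 directly.

**Step 18.** The most likely failure is a stalled or reversible aldol step on the hindered ketone (Morita–Baylis–Hillman reactions of ketones are slow), with epimerization at C2 or acyl loss taking over.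

Fallback from 20 back to 22. Displacement with cesium 2-bromoacrylate would give the 2β-(2-bromoacryloyloxy) ketone F13. An intramolecular Nozaki–Hiyama–Kishi reaction (CrCl2, NiCl2 cat., DMF) would add the α-acrylyl chromium species to the C3 ketone through the same β tether and give 22.

## Further compounds

F1 | step 13 | [(1R,2R,3R)-3-[(tert-butyldimethylsilyl)oxy]-1-{2-[(1S,2S)-1-methyl-2-(prop-1-en-2-yl)cyclopropyl]ethyl}-2-[(E)-2-(phenylsulfonyl)vinyl]cyclopentyl]methanol | CC(C)(C)[Si](C)(C)O[C@@H]1CC[C@](CO)(CC[C@@]2(C)C[C@H]2C(C)=C)[C@H]1/C=C/S(=O)(=O)c1ccccc1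
F2 | step 13 | rings A/B sulfone: 3α-silyloxy-9β-(hydroxymethyl)-6α-methyl-6β-(3-methylbut-2-enyl)-5-[(phenylsulfonyl)methyl] trans-hydrindane (4α-H, 5β-H) | CC(C)(C)[Si](C)(C)O[C@@H]1CC[C@]2(CO)CC[C@@](C)(CC=C(C)C)[C@H](CS(=O)(=O)c3ccccc3)[C@H]21
F3 | step 13 | C10-(2-methylallyl) derivative of F2 (C10 epimers) | CC(C)(C)[Si](C)(C)O[C@@H]1CC[C@]2(CO)CC[C@@](C)(CC=C(C)C)[C@H](C(CC(C)=C)S(=O)(=O)c3ccccc3)[C@H]21
F4 | step 13 | desulfonylated diene: 5-(3-methylbut-3-enyl)-6β-(3-methylbut-2-enyl) analogue of F2 | CC(C)(C)[Si](C)(C)O[C@@H]1CC[C@]2(CO)CC[C@@](C)(CC=C(C)C)[C@H](CCC(C)=C)[C@H]21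
F5 | step 13 | 3α-[(tert-butyldimethylsilyl)oxy]-18,19,20-trinorcyath-12-en-17-ol | CC(C)(C)[Si](C)(C)O[C@@H]1CC[C@]2(CO)CC[C@@]3(C)CC=C(C)CC[C@@H]3[C@H]21
F6 | step 10 | 2-[(1R,2S)-1-methyl-2-(prop-1-en-2-yl)cyclopropyl]acetaldehyde | O=CC[C@@]1(C)C[C@H]1C(C)=C
F7 | step 10 | C8-hydroxy derivative of 13 (C8 epimers) | CC(C)(C)[Si](C)(C)O[C@@H]1CC[C@](C(=O)OC)(C(O)C[C@@]2(C)C[C@H]2C(C)=C)[C@H]1C=C
F8 | step 10 | C8 O-(imidazol-1-ylthiocarbonyl) derivative of F7 | CC(C)(C)[Si](C)(C)O[C@@H]1CC[C@](C(=O)OC)(C(OC(=S)n2ccnc2)C[C@@]3(C)C[C@H]3C(C)=C)[C@H]1C=C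
F9 | step 17 | 17-acetoxy-18,19,20-trinorcyatha-2,12-dien-3-yl trifluoromethanesulfonate | O=S(=O)(OC1=CC[C@]2(COC(C)=O)CC[C@@]3(C)CC=C(C)CC[C@@H]3[C@H]21)C(F)(F)F
F10 | step 17 | allyl 17-acetoxycyatha-2,12,18(19)-trien-20-oate | C=CCOC(=O)C(=C)C1=CC[C@]2(COC(C)=O)CC[C@@]3(C)CC=C(C)CC[C@@H]3[C@H]21
F11 | step 17 | 17-acetoxycyatha-2,12,18(19)-trien-20-oic acid | OC(=O)C(=C)C1=CC[C@]2(COC(C)=O)CC[C@@]3(C)CC=C(C)CC[C@@H]3[C@H]21
F12 | step 17 | 17-acetoxy-2α,3α:12β,13β-diepoxycyath-18(19)-en-20-oic acid (not isolated) | OC(=O)C(=C)[C@@]12O[C@@H]1C[C@]3(COC(C)=O)CC[C@@]4(C)C[C@H]5O[C@@]5(C)CC[C@@H]4[C@H]32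
F13 | step 18 | 17-acetoxy-2β-(2-bromoacryloyloxy)-18,19,20-trinorcyath-12-en-3-one | O=C1[C@@H](OC(=O)C(Br)=C)C[C@]2(COC(C)=O)CC[C@@]3(C)CC=C(C)CC[C@@H]3[C@H]21
A1 | alternative 1 | metathesis diene: 9β-(acetoxymethyl)-3α-silyloxy-6β-allyl-6α-methyl-5-(3-methylbut-3-enyl) trans-hydrindane | CC(C)(C)[Si](C)(C)O[C@@H]1CC[C@]2(COC(C)=O)CC[C@@](C)(CC=C)[C@H](CCC(C)=C)[C@H]21
A2 | alternative 2 | 1,7-enyne: 2-methylene-4-[(1S,7S)-1,4-dimethyl-7-(trimethylsilylethynyl)cyclohept-3-en-1-yl]butyl acetate (descriptors tentative; SMILES defines it) | CC(=O)OCC(=C)CC[C@@]1(C)CC=C(C)CC[C@@H]1C#C[Si](C)(C)C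
A3 | alternative 2 | 17-acetoxy-3-(trimethylsilyl)-18,19,20-trinorcyatha-3,12-dien-2-one | O=C1C[C@]2(COC(C)=O)CC[C@@]3(C)CC=C(C)CC[C@@H]3C2=C1[Si](C)(C)C
A4 | alternative 3 | 3α-[(tert-butyldimethylsilyl)oxy]-18,19,20-trinorcyath-12-en-2β-ol (C17 = CH3) | CC(C)(C)[Si](C)(C)O[C@@H]1[C@@H](O)C[C@]2(C)CC[C@@]3(C)CC=C(C)CC[C@@H]3[C@H]21
A5 | alternative 3 | 3α-[(tert-butyldimethylsilyl)oxy]-18,19,20-trinorcyath-12-ene-2β,17-diol | CC(C)(C)[Si](C)(C)O[C@@H]1[C@@H](O)C[C@]2(CO)CC[C@@]3(C)CC=C(C)CC[C@@H]3[C@H]21
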